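**Plan**

- Cuts (target numbered as a 6-oxabicyclo[3.2.1]octane: bridgeheads C1 and C5, carbinol C2, O6, methylene C7, C8 carrying the side chain): the aryl O–CH2 bond to umbelliferone; the C7–O6 bond of the tetrahydrofuran ring (ring B) and the C2–H bond (ketone); then, in one operation, the C8–CH2 bond between side chain and ring and the C1–CH3 bond; last the C1=C8 alkene of the resulting cyclohexenone (RCM), back to (S)-linalool.
- Enabling feature: C5 (tertiary, O-bearing) is the direct neighbour of C8, and with ring B open C8, C1 and C2 are the β-carbon, α-carbon and carbonyl carbon of a cyclohexenone. The free C5 hydroxyl of a 4-hydroxy-4-methylcyclohex-2-enone can therefore, as its magnesium alkoxide, carry the side-chain Grignard reagent to C8 on its own face, and the enolate so formed is methylated at C1.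
- Forward order: carbocycle (ring A) by RCM; side chain and C1 methyl in step 10; ring B by displacement of a primary triflate by the tertiary hydroxyl; ketone reduction; Mitsunobu attachment of the coumarin.
- Stereochemistry: C5 from (S)-linalool; C8 by alkoxide-directed delivery; C1 by enolate methylation anti to the new chain; C2 by axial hydride addition to the bicyclic ketone; the E alkene by syn-carboalumination.

Key step: step 10

Assumption: (S)-(+)-linalool of high enantiomeric purity is taken as commercially available; centres that are erased later (the lactol carbon of 2, the carbinol carbon of 8 and 9) are carried as mixtures.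

**Route**

Step 1
Reactants: 1 (S)-(+)-linalool
Product: 2 (5S)-5-ethenyl-5-methyloxolan-2-ol (lactol of (4S)-4-hydroxy-4-methylhex-5-enal; both anomers)
Conditions: O3 (1.0 equiv, Sudan red 7B end point), CH2Cl2–MeOH 4:1, NaHCO3, −78 °C; then Me2S, −78 °C → rt
Reagents that add atoms: ozone [O-][O+]=O
Why: Ozonolysis with reductive work-up, in which the electron-rich trisubstituted alkene reacts far faster than the vinyl group next to the carbinol and the released aldehyde closes onto the tertiary hydroxyl as the lactol, the C5 stereocentre being untouched.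

Step 2
Reactants: 3 (4-methoxyphenyl)methanol; 4 2,3-dibromoprop-1-ene
Product: 6 1-{[(2-bromoprop-2-en-1-yl)oxy]methyl}-4-methoxybenzene, via sodium alkoxide 5 (not isolated)
Conditions: NaH, THF, 0 °C; then 4, Bu4NI (cat.), 0 °C → rt
Reagents that add atoms: none
Why: Williamson ether synthesis in which the alkoxide displaces the allylic bromide (direct and allylic attack give the same ether) while the vinylic bromide is inert.

Step 3
Reactants: 6 1-{[(2-bromoprop-2-en-1-yl)oxy]methyl}-4-methoxybenzene; 2 (5S)-5-ethenyl-5-methyloxolan-2-ol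
Product: 8 (6S)-2-{[(4-methoxybenzyl)oxy]methyl}-6-methylocta-1,7-diene-3,6-diol (both C3 epimers), via alkenyllithium 7 (not isolated)
Conditions: 6 (2.6 equiv), t-BuLi (5.2 equiv), Et2O, −78 °C; then 2 (1.0 equiv), −78 → −30 °C
Reagents that add atoms: none
Why: Bromine–lithium exchange gives the 2-lithioallyl ether, which first deprotonates the lactol and then adds to the ring-opened aldehyde (1,2-addition of an alkenyllithium to a lactol), the new carbinol centre forming as both epimers and being erased in step 5.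

Step 4
Reactants: 8 (6S)-2-{[(4-methoxybenzyl)oxy]methyl}-6-methylocta-1,7-diene-3,6-diol
Product: 9 (4S)-2-{[(4-methoxybenzyl)oxy]methyl}-4-methylcyclohex-2-ene-1,4-diol (both C1 epimers)
Conditions: second-generation Grubbs catalyst (H2IMes)(PCy3)Cl2Ru=CHPh (5 mol %), CH2Cl2 (0.01 M), 40 °C
Reagents that add atoms: none
Why: Ring-closing olefin metathesis of a 1,7-diene, in which the vinyl group loads the ruthenium carbene and closure onto the 1,1-disubstituted alkene gives the six-membered ring with a trisubstituted alkene and loss of ethene.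

Step 5
Reactants: 9 (4S)-2-{[(4-methoxybenzyl)oxy]methyl}-4-methylcyclohex-2-ene-1,4-diol
Product: 10 (4S)-4-hydroxy-2-{[(4-methoxybenzyl)oxy]methyl}-4-methylcyclohex-2-en-1-one
Conditions: MnO2 (activated, 15 equiv), CH2Cl2, rt
Reagents that add atoms: none
Why: Chemoselective allylic oxidation with MnO2, which oxidises only the secondary allylic alcohol, leaves the tertiary alcohol alone and converges both carbinol epimers to one enone.

Step 6
Reactants: 11 (but-3-yn-1-yloxy)(tert-butyl)dimethylsilane
Product: 14 (2E)-5-[(tert-butyldimethylsilyl)oxy]-3-methylpent-2-en-1-ol, via alkenylalane 12 (not isolated), via lithium alanate 13 (not isolated)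
Conditions: Me3Al (2.5 equiv), Cp2ZrCl2 (0.25 equiv), CH2Cl2, 0 °C → rt; volatiles removed; n-BuLi (1.1 equiv), THF–hexane, −78 °C; (CH2O)n, −78 °C → rt
Reagents that add atoms: trimethylaluminium C[Al](C)C; paraformaldehyde (as formaldehyde) C=O
Why: Negishi zirconium-catalysed carboalumination, a syn addition of methyl and aluminium across the terminal alkyne (methyl to the internal carbon) that fixes the E trisubstituted alkene, followed by transfer of the alkenyl group of the alanate to formaldehyde with retention.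

Step 7
Reactants: 14 (2E)-5-[(tert-butyldimethylsilyl)oxy]-3-methylpent-2-en-1-ol
Product: 15 tert-butyl({(2E)-5-[(tert-butyldimethylsilyl)oxy]-3-methylpent-2-en-1-yl}oxy)diphenylsilane
Conditions: TBDPSCl, imidazole, CH2Cl2, 0 °C → rt
Reagents that add atoms: tert-butyl(chloro)diphenylsilane CC(C)(C)[Si](Cl)(c1ccccc1)c1ccccc1
Why: Imidazole-promoted silylation of the primary allylic alcohol to an ether that should outlast the Grignard, oxidative, triflation and hydride steps.

Step 8
Reactants: 15 tert-butyl({(2E)-5-[(tert-butyldimethylsilyl)oxy]-3-methylpent-2-en-1-yl}oxy)diphenylsilane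
Product: 16 (3E)-5-[(tert-butyldiphenylsilyl)oxy]-3-methylpent-3-en-1-ol
Conditions: PPTS (0.2 equiv), MeOH, rt
Reagents that add atoms: none
Why: Acid-catalysed methanolysis, which cleaves the primary TBS ether far faster than the bulkier and more acid-stable TBDPS ether.

Step 9
Reactants: 16 (3E)-5-[(tert-butyldiphenylsilyl)oxy]-3-methylpent-3-en-1-ol
Product: 17 {[(2E)-5-bromo-3-methylpent-2-en-1-yl]oxy}(tert-butyl)diphenylsilane
Conditions: CBr4, PPh3, CH2Cl2, 0 °C
Reagents that add atoms: tetrabromomethane BrC(Br)(Br)Br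
Why: Appel bromination, an SN2 displacement of the oxyphosphonium group by bromide at the unhindered primary carbon that leaves the allylic silyl ether and the alkene geometry alone.

Step 10
Reactants: 17 {[(2E)-5-bromo-3-methylpent-2-en-1-yl]oxy}(tert-butyl)diphenylsilane; 10 (4S)-4-hydroxy-2-{[(4-methoxybenzyl)oxy]methyl}-4-methylcyclohex-2-en-1-one
Product: 21 (2R,3R,4S)-3-{(3E)-5-[(tert-butyldiphenylsilyl)oxy]-3-methylpent-3-en-1-yl}-4-hydroxy-2-{[(4-methoxybenzyl)oxy]methyl}-2,4-dimethylcyclohexan-1-one, via Grignard reagent 18 (not isolated), via chloromagnesium alkoxide 19 (not isolated), via magnesium enolate 20 (not isolated)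
Conditions: 17, Mg (BrCH2CH2Br-activated), THF, 40 °C (gives 18); 10, t-BuMgCl (1.0 equiv), THF, −78 °C (gives 19); 18 (1.6 equiv) added, −78 → −20 °C; then MeI (6 equiv), DMPU, −20 → 5 °C
Reagents that add atoms: iodomethane CI
Why: The C4 chloromagnesium alkoxide of 19 binds the Grignard reagent 18 and passes its alkyl group to the neighbouring β-carbon C3 through a magnesium-bridged cyclic transition state, and the magnesium enolate 20 so formed (C1–C2) is C-methylated by MeI in the same flask. The closest known reaction type is the alkoxide-directed (ligand-assisted) conjugate addition of Grignard reagents to 4-hydroxycyclohex-2-enones and quinols, combined with the usual alkyl halide capture of a conjugate-addition enolate (three-component coupling). No ring is closed in this step. C3 (R, the later C8) is set by delivery on the face of the C4 oxygen, reinforced by the larger C4 methyl on the opposite face; C2 (R, the later bridgehead C1) is set because MeI approaches the enolate anti to the new C3 chain and to the 1,3-related C4 alkoxide, so that CH2OPMB ends cis to both. The step needs 1,4- over 1,2-addition, secured because the carbonyl carbon is para to C4 and out of reach of the alkoxide-bound reagent while C3 is adjacent, and it needs alkylation at C2 rather than C6, secured because the conjugate addition generates the enolate regiospecifically. The poor leaving group (4-methoxybenzyl oxide), the magnesium counter-ion and the low temperature should hold back β-elimination from 20.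

Step 11
Reactants: 21 (2R,3R,4S)-3-{(3E)-5-[(tert-butyldiphenylsilyl)oxy]-3-methylpent-3-en-1-yl}-4-hydroxy-2-{[(4-methoxybenzyl)oxy]methyl}-2,4-dimethylcyclohexan-1-one
Product: 22 (2R,3R,4S)-3-{(3E)-5-[(tert-butyldiphenylsilyl)oxy]-3-methylpent-3-en-1-yl}-4-hydroxy-2-(hydroxymethyl)-2,4-dimethylcyclohexan-1-one
Conditions: DDQ (1.3 equiv), CH2Cl2–pH 7 phosphate buffer 10:1, 0 °C
Reagents that add atoms: none
Why: Oxidative cleavage of the 4-methoxybenzyl ether by DDQ (hydride abstraction at the electron-rich benzylic carbon and hydrolysis of the oxocarbenium ion), under buffered conditions that should spare the silyl ether, the alkene and the ketone.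

Step 12
Reactants: 22 (2R,3R,4S)-3-{(3E)-5-[(tert-butyldiphenylsilyl)oxy]-3-methylpent-3-en-1-yl}-4-hydroxy-2-(hydroxymethyl)-2,4-dimethylcyclohexan-1-one
Product: 24 (1R,5S,8R)-8-{(3E)-5-[(tert-butyldiphenylsilyl)oxy]-3-methylpent-3-en-1-yl}-1,5-dimethyl-6-oxabicyclo[3.2.1]octan-2-one, via primary triflate 23 (not isolated)
Conditions: Tf2O (1.1 equiv), 2,6-lutidine (3 equiv), CH2Cl2, −78 → 0 °C
Reagents that add atoms: none
Why: Selective triflation of the primary alcohol followed by intramolecular Williamson-type etherification, a 5-exo-tet displacement by the tertiary hydroxyl that is 1,3-diaxial to CH2OTf in the chair holding the side chain and both methyls equatorial, under a weak base that avoids retro-aldol loss of formaldehyde.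

Step 13
Reactants: 24 (1R,5S,8R)-8-{(3E)-5-[(tert-butyldiphenylsilyl)oxy]-3-methylpent-3-en-1-yl}-1,5-dimethyl-6-oxabicyclo[3.2.1]octan-2-one
Product: 25 (1R,2R,5S,8R)-8-{(3E)-5-[(tert-butyldiphenylsilyl)oxy]-3-methylpent-3-en-1-yl}-1,5-dimethyl-6-oxabicyclo[3.2.1]octan-2-ol
Conditions: NaBH4, MeOH, −20 → 0 °C
Reagents that add atoms: none
Why: Borohydride reduction of a cyclohexanone, in which hydride adds axially from the face opposite the C7 methylene that sits axial on the neighbouring bridgehead, giving the equatorial (2R) alcohol cis to the ether bridge.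

Step 14
Reactants: 25 (1R,2R,5S,8R)-8-{(3E)-5-[(tert-butyldiphenylsilyl)oxy]-3-methylpent-3-en-1-yl}-1,5-dimethyl-6-oxabicyclo[3.2.1]octan-2-ol
Product: 26 (1R,2R,5S,8R)-8-[(3E)-5-hydroxy-3-methylpent-3-en-1-yl]-1,5-dimethyl-6-oxabicyclo[3.2.1]octan-2-ol
Conditions: TBAF, THF, rt
Reagents that add atoms: none
Why: Fluoride-mediated desilylation driven by Si–F bond formation, to which no other group in the molecule responds.

Step 15
Reactants: 26 (1R,2R,5S,8R)-8-[(3E)-5-hydroxy-3-methylpent-3-en-1-yl]-1,5-dimethyl-6-oxabicyclo[3.2.1]octan-2-ol; 27 7-hydroxy-2H-chromen-2-one (umbelliferone)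
Product: 28 7-({(2E)-5-[(1R,2R,5S,8R)-2-hydroxy-1,5-dimethyl-6-oxabicyclo[3.2.1]octan-8-yl]-3-methylpent-2-en-1-yl}oxy)-2H-chromen-2-one
Conditions: PPh3, DIAD, THF, 0 °C → rt
Reagents that add atoms: none
Why: Mitsunobu etherification, in which the primary allylic alcohol is activated as its oxyphosphonium salt and displaced by the acidic phenol (SN2 at the primary carbon, alkene geometry retained) while the hindered secondary alcohol next to the quaternary bridgehead should not react.

**Compound list**

1 | (S)-(+)-linalool, (3S)-3,7-dimethylocta-1,6-dien-3-ol | C=C[C@@](C)(O)CCC=C(C)C | starting material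
2 | (5S)-5-ethenyl-5-methyloxolan-2-ol (both anomers) | C=C[C@]1(C)CCC(O)O1 | intermediate
3 | (4-methoxyphenyl)methanol | COc1ccc(CO)cc1 | starting material
4 | 2,3-dibromoprop-1-ene | C=C(Br)CBr | starting material
5 | sodium (4-methoxyphenyl)methanolate | [Na+].[O-]Cc1ccc(OC)cc1 | intermediate
6 | 1-{[(2-bromoprop-2-en-1-yl)oxy]methyl}-4-methoxybenzene | C=C(Br)COCc1ccc(OC)cc1 | intermediate
7 | {3-[(4-methoxybenzyl)oxy]prop-1-en-2-yl}lithium | [Li]C(=C)COCc1ccc(OC)cc1 | intermediate
8 | (6S)-2-{[(4-methoxybenzyl)oxy]methyl}-6-methylocta-1,7-diene-3,6-diol (both C3 epimers) | C=C[C@@](C)(O)CCC(O)C(=C)COCc1ccc(OC)cc1 | intermediate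
9 | (4S)-2-{[(4-methoxybenzyl)oxy]methyl}-4-methylcyclohex-2-ene-1,4-diol (both C1 epimers) | C[C@@]1(O)C=C(COCc2ccc(OC)cc2)C(O)CC1 | intermediate
10 | (4S)-4-hydroxy-2-{[(4-methoxybenzyl)oxy]methyl}-4-methylcyclohex-2-en-1-one | C[C@@]1(O)C=C(COCc2ccc(OC)cc2)C(=O)CC1 | intermediate
11 | (but-3-yn-1-yloxy)(tert-butyl)dimethylsilane | C#CCCO[Si](C)(C)C(C)(C)C | starting material
12 | {(1E)-4-[(tert-butyldimethylsilyl)oxy]-2-methylbut-1-en-1-yl}dimethylalane | C/C(CCO[Si](C)(C)C(C)(C)C)=C\[Al](C)C | intermediate
13 | lithium butyl{(1E)-4-[(tert-butyldimethylsilyl)oxy]-2-methylbut-1-en-1-yl}dimethylalanate | [Li+].C/C(CCO[Si](C)(C)C(C)(C)C)=C\[Al-](C)(C)CCCC | intermediate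
14 | (2E)-5-[(tert-butyldimethylsilyl)oxy]-3-methylpent-2-en-1-ol | C/C(CCO[Si](C)(C)C(C)(C)C)=C\CO | intermediate
15 | tert-butyl({(2E)-5-[(tert-butyldimethylsilyl)oxy]-3-methylpent-2-en-1-yl}oxy)diphenylsilane | C/C(CCO[Si](C)(C)C(C)(C)C)=C\CO[Si](c1ccccc1)(c1ccccc1)C(C)(C)C | intermediate
16 | (3E)-5-[(tert-butyldiphenylsilyl)oxy]-3-methylpent-3-en-1-ol | C/C(CCO)=C\CO[Si](c1ccccc1)(c1ccccc1)C(C)(C)C | intermediate
17 | {[(2E)-5-bromo-3-methylpent-2-en-1-yl]oxy}(tert-butyl)diphenylsilane | C/C(CCBr)=C\CO[Si](c1ccccc1)(c1ccccc1)C(C)(C)C | intermediate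
18 | bromo{(3E)-5-[(tert-butyldiphenylsilyl)oxy]-3-methylpent-3-en-1-yl}magnesium | C/C(CC[Mg]Br)=C\CO[Si](c1ccccc1)(c1ccccc1)C(C)(C)C | intermediate
19 | chloromagnesium (1S)-3-{[(4-methoxybenzyl)oxy]methyl}-1-methyl-4-oxocyclohex-2-en-1-olate | C[C@@]1(O[Mg]Cl)C=C(COCc2ccc(OC)cc2)C(=O)CC1 | intermediate
20 | C1–C2 bromomagnesium enolate and C4 chloromagnesium alkoxide of (3R,4S)-3-{(3E)-5-[(tert-butyldiphenylsilyl)oxy]-3-methylpent-3-en-1-yl}-4-hydroxy-2-{[(4-methoxybenzyl)oxy]methyl}-4-methylcyclohexan-1-one | C/C(=C\CO[Si](c1ccccc1)(c1ccccc1)C(C)(C)C)CC[C@@H]1C(COCc2ccc(OC)cc2)=C(O[Mg]Br)CC[C@]1(C)O[Mg]Cl | intermediate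
21 | (2R,3R,4S)-3-{(3E)-5-[(tert-butyldiphenylsilyl)oxy]-3-methylpent-3-en-1-yl}-4-hydroxy-2-{[(4-methoxybenzyl)oxy]methyl}-2,4-dimethylcyclohexan-1-one | C/C(=C\CO[Si](c1ccccc1)(c1ccccc1)C(C)(C)C)CC[C@@H]1[C@](C)(COCc2ccc(OC)cc2)C(=O)CC[C@]1(C)O | intermediate
22 | (2R,3R,4S)-3-{(3E)-5-[(tert-butyldiphenylsilyl)oxy]-3-methylpent-3-en-1-yl}-4-hydroxy-2-(hydroxymethyl)-2,4-dimethylcyclohexan-1-one | C/C(=C\CO[Si](c1ccccc1)(c1ccccc1)C(C)(C)C)CC[C@@H]1[C@](C)(CO)C(=O)CC[C@]1(C)O | intermediate
23 | primary trifluoromethanesulfonate of 22 | C/C(=C\CO[Si](c1ccccc1)(c1ccccc1)C(C)(C)C)CC[C@@H]1[C@](C)(COS(=O)(=O)C(F)(F)F)C(=O)CC[C@]1(C)O | intermediate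
24 | (1R,5S,8R)-8-{(3E)-5-[(tert-butyldiphenylsilyl)oxy]-3-methylpent-3-en-1-yl}-1,5-dimethyl-6-oxabicyclo[3.2.1]octan-2-one | C/C(=C\CO[Si](c1ccccc1)(c1ccccc1)C(C)(C)C)CC[C@@H]1[C@]2(C)CO[C@@]1(C)CCC2=O | intermediate
25 | (1R,2R,5S,8R)-8-{(3E)-5-[(tert-butyldiphenylsilyl)oxy]-3-methylpent-3-en-1-yl}-1,5-dimethyl-6-oxabicyclo[3.2.1]octan-2-ol | C/C(=C\CO[Si](c1ccccc1)(c1ccccc1)C(C)(C)C)CC[C@@H]1[C@]2(C)CO[C@@]1(C)CC[C@H]2O | intermediate
26 | (1R,2R,5S,8R)-8-[(3E)-5-hydroxy-3-methylpent-3-en-1-yl]-1,5-dimethyl-6-oxabicyclo[3.2.1]octan-2-ol | C/C(=C\CO)CC[C@@H]1[C@]2(C)CO[C@@]1(C)CC[C@H]2O | intermediate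
27 | 7-hydroxy-2H-chromen-2-one (umbelliferone) | O=c1ccc2ccc(O)cc2o1 | starting material
28 | 7-({(2E)-5-[(1R,2R,5S,8R)-2-hydroxy-1,5-dimethyl-6-oxabicyclo[3.2.1]octan-8-yl]-3-methylpent-2-en-1-yl}oxy)-2H-chromen-2-one | C/C(=C\COc1ccc2ccc(=O)oc2c1)CC[C@@H]1[C@]2(C)CO[C@@]1(C)CC[C@H]2O | target

**Step count**

Total steps: 15. Longest linear sequence: 10 steps (1 → 28 through steps 1, 3, 4, 5, 10, 11, 12, 13, 14, 15; the side-chain branch 11 → 28 through steps 6 to 15 is equally long).

**Steps most likely to fail**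

Step 10. The hindered, fully substituted magnesium enolate 20 may take up the methyl group more slowly than it loses the β-(4-methoxybenzyl)oxy group by E1cB elimination, or it may simply be protonated at work-up. Grignard reagent that is not bound to the alkoxide may also add to the carbonyl group. The fallback sets out from 10 and 17 and returns at 21. The directed addition is run in the same way, but enolate 20 is silylated instead of alkylated (TMSCl, Et3N, HMPA, −78 °C). This should give the bis(trimethylsilyl) compound F1, a silyl enol ether and tertiary silyl ether that stores the regiodefined enolate in a non-basic, isolable form from which carbonyl adducts can be separated. MeLi (THF, 0 °C) then cleaves only the enol silane to the lithium enolate F2. This more reactive enolate is methylated at low temperature (MeI, HMPA, −78 → −40 °C) on the same face as in step 10 to the O-silylated ketone F3. Citric acid in MeOH removes the tertiary trimethylsilyl ether and returns 21.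

Step 3. The 2-lithioallyl ether 7 may decay by β-elimination of lithium alkoxide (to allene) before it adds, and proton transfer from the lactol consumes reagent and leaves the aldehyde largely masked as its lactolate, so addition may stay incomplete. The fallback sets out from 6 and 2 and returns at 8. Bromide 6 is coupled with the hydroxy aldehyde form of 2 under Nozaki–Hiyama–Kishi conditions (CrCl2 in excess, NiCl2 catalytic, DMF–THF, rt). The coupling runs through the alkenylchromium dichloride F4, a non-basic organometallic that is formed in the presence of the aldehyde and tolerates free hydroxyl groups, and should give 8 directly.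

Step 12. Displacement at the primary carbon next to a quaternary centre may be slow enough for the triflate 23 to ionise or rearrange, or for the tertiary hydroxyl to be sulfonylated and eliminated, before the ring closes. The fallback sets out from 22 and returns at 24. The primary alcohol is oxidised with Dess–Martin periodinane (NaHCO3, CH2Cl2, 0 °C). The aldehyde is captured at once by the 1,3-diaxial tertiary hydroxyl as the bridged lactol F5. This is reduced through its oxocarbenium ion with Et3SiH and BF3·OEt2 (CH2Cl2, −78 °C) to the cyclic ether 24 (reductive etherification).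

**Further compounds**

F1 | step 10 | tert-butyl{[(2E)-5-{(1R,6S)-2-{[(4-methoxybenzyl)oxy]methyl}-6-methyl-3,6-bis[(trimethylsilyl)oxy]cyclohex-2-en-1-yl}-3-methylpent-2-en-1-yl]oxy}diphenylsilane | C/C(=C\CO[Si](c1ccccc1)(c1ccccc1)C(C)(C)C)CC[C@@H]1C(COCc2ccc(OC)cc2)=C(O[Si](C)(C)C)CC[C@]1(C)O[Si](C)(C)C
F2 | step 10 | lithium enolate obtained from F1 by cleavage of the enol silane (tertiary trimethylsilyl ether retained) | C/C(=C\CO[Si](c1ccccc1)(c1ccccc1)C(C)(C)C)CC[C@@H]1C(COCc2ccc(OC)cc2)=C(O[Li])CC[C@]1(C)O[Si](C)(C)C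
F3 | step 10 | (2R,3R,4S)-3-{(3E)-5-[(tert-butyldiphenylsilyl)oxy]-3-methylpent-3-en-1-yl}-2-{[(4-methoxybenzyl)oxy]methyl}-2,4-dimethyl-4-[(trimethylsilyl)oxy]cyclohexan-1-one | C/C(=C\CO[Si](c1ccccc1)(c1ccccc1)C(C)(C)C)CC[C@@H]1[C@](C)(COCc2ccc(OC)cc2)C(=O)CC[C@]1(C)O[Si](C)(C)C
F4 | step 3 | dichloro{3-[(4-methoxybenzyl)oxy]prop-1-en-2-yl}chromium | C=C([Cr](Cl)Cl)COCc1ccc(OC)cc1
F5 | step 12 | (1R,5S,8R)-8-{(3E)-5-[(tert-butyldiphenylsilyl)oxy]-3-methylpent-3-en-1-yl}-7-hydroxy-1,5-dimethyl-6-oxabicyclo[3.2.1]octan-2-one (both C7 epimers) | C/C(=C\CO[Si](c1ccccc1)(c1ccccc1)C(C)(C)C)CC[C@@H]1[C@]2(C)C(O)O[C@@]1(C)CCC2=O
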